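## Analysis of the target

The target is a 1,2-dioxolane-3-acetic acid. The ring is O1–O2–C3–C4–C5; C3 carries a methyl group and the CH2CO2H arm (C2, C1), and C5 carries a methyl group and the chain C6–C17, which ends in a phenyl ring. This numbering (C1 = carboxyl carbon, C17 = carbon bonded to phenyl) is used for every intermediate.

There are three stereocentres: C3 (S), C5 (R) and C7 (R). The two ring methyl groups are trans, so the C5 methyl lies on the ring face of the acetic acid arm and the long chain on the face of the C3 methyl. C7 is a methyl-branched CH separated from the ring by the C6 methylene and cannot relay stereochemical information to it. C14=C15 and C16=C17 are both E and conjugated with the phenyl ring.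

The sensitive groups are the O–O bond (reductants, low-valent metals, heat), the ester β to a peroxide oxygen (enolisation can expel the peroxide) and the styryl diene (electrophilic halogen, radicals, acid). The difficulty is that both peroxide carbons are fully substituted and each is differentiated only by methyl against CH2. Neither can be corrected by epimerisation, and the absolute configuration of the ring has to be set independently of C7.

The strategy rests on C5: it bears a methyl group and two methylenes (C4 and C6), so it can be the internal carbon of a 1,1-disubstituted alkene whose terminal carbon becomes the C5 methyl. A C3 hydroperoxide of fixed configuration can then close the ring onto that alkene through an iodonium ion.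

## Retrosynthetic reasoning

**27 to 26.** The acid is released last from its methyl ester, so that a neutral, chromatographable ester is carried through all peroxide chemistry. The forward step is a mild saponification.

**26 to 23 and 24.** The C14=C15 bond is cut. The styryl diene would not survive electrophilic iodine, tin radicals or acidic perhydrolysis, so it is attached after the ring is complete. Phosphonate 24 brings C15–C17 and the phenyl ring with one E alkene already in place. The forward olefination has to give the second E alkene without enolising the ester.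

**23 to 21.** Aldehyde 23 is traced back through alcohol 22 to silyl ether 21; the C14 oxygen stays protected by one robust group from the first step onwards.

**21 to 20.** The C5 methyl is traced back to an iodomethyl group. The C–I bond is the scar of the ring closure, and the forward step must replace iodine by hydrogen without breaking the O–O bond two atoms away.

**20 to 19.** The O–C5 bond is cut. This is the best place to open the ring because C5 has no heteroatom partner other than the peroxide and is flanked by two methylenes and a methyl. The precursor is therefore simply an alkene, and the nucleophile is a hydroperoxide on C3 whose configuration is already fixed. The forward reaction must form the O–C5 bond at the substituted alkene carbon (5-exo) and create C5.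

**19 to 14.** The methyl ester arm is traced back to the hydroxyethyl arm of 14. The alcohol has to be oxidised while the hydroperoxide is masked (15, 17, 18), because a free hydroperoxide would add to the intermediate aldehyde.

**14 to 13.** The C3–O bond is cut. A tertiary hydroperoxide of defined configuration is best made by invertive perhydrolysis of a strained cyclic ether, so 14 is traced back to the 2,2-disubstituted oxetane 13. Its ring oxygen becomes the C1 hydroxyl. The forward step must open the oxetane at the quaternary carbon with inversion and leave the C5=CH2 bond alone.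

**13 to 12.** The C5=CH2 bond is traced back to ketone 12. The forward methylenation has to be non-basic, because the ketone has the oxetane oxygen in the β position.

**12 to 10 and 11.** The C5–C6 bond is cut between an acyl carbon and a primary carbanion, giving Weinreb amide 10 and Grignard reagent 11 (from bromide 6). This keeps C7 one carbon away from the bond being formed and makes the route convergent.

**10 to 7.** Oxetane 10 is traced back through tosylate 9 and diol amide 8 to mevalonolactone. The lactone carries the quaternary carbinol carbon with exactly the two arms needed: the acyl arm becomes C4–C5 and the hydroxyethyl arm becomes C2–C1. Amide formation and oxetane closure retain the carbinol C–O bond and the perhydrolysis inverts it. With this assignment of the arms the (S)-lactone 7 is required; the natural (R)-lactone would lead through the same sequence to the C3 epimer.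

**6 to 2 and 3.** The C8–C9 bond is cut. Bromo alcohol 3 supplies C6–C8 with the C7 stereocentre, and Grignard reagent 4 (from 2, made from 1) supplies C9–C14. The hydroxyl of 5 is then exchanged for bromide to give 6.

## Alternatives that were turned down

**Alternative 1:** Both ring C–O bonds are disconnected back to dioxygen. The 3-ethenyl-3,5-dimethyl-1,2-dioxolane A1 would come from the vinylcyclopropane A2 by thiyl-radical-catalysed oxygenation (diphenyl disulfide, light, O2).

- Forward key step: the thiyl radical adds to the vinyl CH2, the cyclopropane opens to the tertiary C5 radical, O2 is captured, and the peroxyl radical closes 5-exo on C3 and releases the thiyl radical. The vinyl group of A1 would later be converted into the CH2CO2H arm.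
- For it: one step makes the ring and both C–O bonds, and A2 needs no defined configuration.
- Against it: C5 passes through a planar radical and C3 through an sp2 carbon, so nothing in A2 can be transmitted. A1 would form in both relative configurations and in both absolute senses of the ring. The only fixed centre, C7, is too remote to allow separation of the mirror-image rings. Anti-Markovnikov oxidation of the vinyl group next to an O–O bond is a further burden.
- Comparison: it reaches the ring in fewer steps than the chosen route, but it cannot deliver the single stereoisomer. The chosen route spends steps to fix C3 absolutely before the ring is closed.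

**Alternative 2:** The O2–C3 bond is disconnected. The 3-(2-hydroxyethyl) dioxolane A3 would come from the hydroperoxy oxetane A4, itself available from 13 by cobalt-catalysed hydroperoxysilylation of the C5=CH2 bond.

- Forward key step: under a catalytic silyl triflate the tertiary C5 hydroperoxide attacks the quaternary oxetane carbon from the rear (5-exo, inversion at C3), and the oxetane oxygen leaves as the hydroxyethyl arm.
- For it: delivery of the peroxide is intramolecular and so more SN2-like than a bimolecular perhydrolysis. No hydroperoxide masking is needed, because the peroxide is already a dialkyl peroxide when the alcohol is released. It starts from the same oxetane 13 and is about two steps shorter.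
- Against it: the C5 hydroperoxide is installed with no facial control, so both C5 epimers are carried here as well. The ring closure asks a tertiary hydroperoxide to displace at a fully substituted carbon; if the oxetane ionises first, C3 is scrambled in the very step that closes the ring, and one of the resulting isomers is the practically inseparable mirror-image ring.
- Comparison: this alternative is stronger on step count and at least equal on fidelity at C3. In its place the chosen strategy offers a ring closure that does not involve C3 at all: C3 is made and purified on an open-chain compound, the ring is then closed by a fast, irreversible halonium reaction under neutral conditions, and the iodomethyl group helps the separation of the C5 epimers. Alternative 2 is kept as the fallback for step 9.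

**Alternative 3:** The C3–C4 and C5–O1 bonds are disconnected. The 3-(2-acetoxyethyl) dioxolane A5 would come from the silylperoxy ketal A6 and the 1,1-disubstituted alkene A7 with SnCl4.

- Forward key step: A6 ionises to a peroxycarbenium ion, the CH2 terminus of A7 attacks it to form C3–C4, and the silylperoxy oxygen closes on the tertiary C5 cation.
- For it: it is the most convergent plan. A C–C bond and the ring are made together from two fragments that need only a few steps each.
- Against it: the peroxycarbenium ion is planar and achiral and the C5 cation is planar, so neither C3 nor C5 is controlled in the absolute sense. Only a modest cis/trans preference can be expected, and C7 again cannot resolve the mirror-image rings.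
- Comparison: it is clearly stronger on convergence and step count. The chosen strategy supplies what it lacks, the absolute configuration of C3 from the chiral pool, and leaves only C5 to chromatography.

Key step: step 14

Remark: (S)-mevalonolactone 7, the antipode of the natural lactone, is assumed to be purchasable in enantiopure form.

## Route

Step 1
Reactants: 1 6-bromohexan-1-ol
Product: 2 [(6-bromohexyl)oxy](tert-butyl)diphenylsilane
Conditions: TBDPSCl, imidazole, CH2Cl2, 0 °C to rt
Reagents that add atoms: tert-butyl(chloro)diphenylsilane, CC(C)(C)[Si](Cl)(c1ccccc1)c1ccccc1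
Why: Standard silylation of a primary alcohol; the TBDPS ether tolerates Grignard formation, the acidic perhydrolysis, the oxidations and the radical step, and the primary bromide is not touched.

Step 2
Reactants: 2 [(6-bromohexyl)oxy](tert-butyl)diphenylsilane; 3 (S)-3-bromo-2-methylpropan-1-ol
Product: 5 (2R)-9-[(tert-butyldiphenylsilyl)oxy]-2-methylnonan-1-ol, via alkylmagnesium bromide 4 (not isolated)
Conditions: 2, Mg, THF, rt; then 3 (0.4 equiv), Li2CuCl4 (5 mol%), THF, −20 °C to rt
Reagents that add atoms: none
Why: Copper-catalysed sp3–sp3 coupling of a Grignard reagent with a primary alkyl bromide (Kochi-type); the first equivalent of 4 converts the hydroxyl of 3 into its magnesium alkoxide and the second displaces bromide to form C8–C9. C7 is not involved, and its descriptor changes from S to R only because the priorities change.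

Step 3
Reactants: 5 (2R)-9-[(tert-butyldiphenylsilyl)oxy]-2-methylnonan-1-ol
Product: 6 {[(8R)-9-bromo-8-methylnonyl]oxy}(tert-butyl)diphenylsilane
Conditions: CBr4, PPh3, CH2Cl2, 0 °C
Reagents that add atoms: carbon tetrabromide, BrC(Br)(Br)Br
Why: Appel bromination; substitution takes place at the primary C6 carbon, so C7 cannot epimerise and the silyl ether is inert.

Step 4
Reactants: 7 (S)-mevalonolactone [(4S)-4-hydroxy-4-methyloxan-2-one]
Product: 8 (3S)-3,5-dihydroxy-N-methoxy-N,3-dimethylpentanamide
Conditions: MeNH(OMe)·HCl, AlMe3, CH2Cl2, 0 °C to rt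
Reagents that add atoms: N,O-dimethylhydroxylamine hydrochloride, CNOC.Cl
Why: Weinreb aminolysis of a lactone by the aluminium amide; the quaternary carbinol carbon (future C3) is not touched, the acyl carbon becomes C5 and the liberated hydroxyethyl arm becomes C2–C1.

Step 5
Reactants: 8 (3S)-3,5-dihydroxy-N-methoxy-N,3-dimethylpentanamide
Product: 9 (3S)-3-hydroxy-5-[methoxy(methyl)amino]-3-methyl-5-oxopentyl 4-methylbenzenesulfonate
Conditions: TsCl, Et3N, DMAP (cat.), CH2Cl2, 0 °C
Reagents that add atoms: 4-methylbenzenesulfonyl chloride, Cc1ccc(cc1)S(Cl)(=O)=O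
Why: Selective sulfonylation of the primary hydroxyl in the presence of the tertiary one; it is run directly on crude 8 so that the 5-hydroxy amide does not close back to the lactone.

Step 6
Reactants: 9 (3S)-3-hydroxy-5-[methoxy(methyl)amino]-3-methyl-5-oxopentyl 4-methylbenzenesulfonate
Product: 10 N-methoxy-N-methyl-2-[(2S)-2-methyloxetan-2-yl]acetamide
Conditions: KOtBu, THF, 0 °C to rt
Reagents that add atoms: none
Why: Intramolecular Williamson etherification (4-exo-tet) of the tertiary alkoxide onto the primary tosylate; the C3–O bond is kept, so the configuration of the quaternary carbon is retained.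

Step 7
Reactants: 6 {[(8R)-9-bromo-8-methylnonyl]oxy}(tert-butyl)diphenylsilane; 10 N-methoxy-N-methyl-2-[(2S)-2-methyloxetan-2-yl]acetamide
Product: 12 (4R)-11-[(tert-butyldiphenylsilyl)oxy]-4-methyl-1-[(2S)-2-methyloxetan-2-yl]undecan-2-one, via alkylmagnesium bromide 11 (not isolated)
Conditions: 6, Mg, THF, rt; then 10, THF, 0 °C; aq. NH4Cl
Reagents that add atoms: none
Why: Weinreb ketone synthesis forming C5–C6; the chelated tetrahedral intermediate prevents over-addition. A Grignard reagent is chosen over an organolithium to limit deprotonation at C4, which would open the oxetane by β-elimination.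

Step 8
Reactants: 12 (4R)-11-[(tert-butyldiphenylsilyl)oxy]-4-methyl-1-[(2S)-2-methyloxetan-2-yl]undecan-2-one
Product: 13 tert-butyl({(8R)-8-methyl-10-methylidene-11-[(2R)-2-methyloxetan-2-yl]undecyl}oxy)diphenylsilane
Conditions: Cp2TiMe2, toluene, 65 °C, dark
Reagents that add atoms: dimethyltitanocene (Cp2TiMe2), [CH3-].[CH3-].[Ti+4].c1cc[cH-]c1.c1cc[cH-]c1
Why: Petasis methylenation: the thermally formed Cp2Ti=CH2 converts the C5 carbonyl into C5=CH2 through an oxatitanacyclobutane. The reagent is not basic, so the β-oxetanyl ketone is not enolised; the oxetane descriptor changes to R only through the change in priorities.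

Step 9
Reactants: 13 tert-butyl({(8R)-8-methyl-10-methylidene-11-[(2R)-2-methyloxetan-2-yl]undecyl}oxy)diphenylsilane
Product: 14 (3S,7R)-14-[(tert-butyldiphenylsilyl)oxy]-3-hydroperoxy-3,7-dimethyl-5-methylidenetetradecan-1-ol
Conditions: H2O2 (anhydrous, in Et2O, 10 equiv), TMSOTf (0.2 equiv), Et2O, −78 to −40 °C
Reagents that add atoms: hydrogen peroxide, OO
Why: Lewis-acid-promoted perhydrolysis of a 2,2-disubstituted oxetane, a known route to 3-hydroperoxyalkan-1-ols; H2O2 attacks the activated oxetane at its more substituted carbon from the side opposite the departing oxygen, so C3 is formed with inversion of the lactone-derived centre and the ring oxygen becomes the C1 hydroxyl. Low temperature, ether and a large excess of H2O2 keep the opening bimolecular and keep the C5=CH2 bond and the silyl ether out of play.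

Step 10
Reactants: 14 (3S,7R)-14-[(tert-butyldiphenylsilyl)oxy]-3-hydroperoxy-3,7-dimethyl-5-methylidenetetradecan-1-ol
Product: 15 (3S,7R)-14-[(tert-butyldiphenylsilyl)oxy]-3,7-dimethyl-5-methylidene-3-[(triethylsilyl)peroxy]tetradecan-1-ol
Conditions: TESCl (1.05 equiv), Et3N, CH2Cl2, −40 °C
Reagents that add atoms: chlorotriethylsilane, CC[Si](Cl)(CC)CC
Why: Chemoselective O-silylation: the hydroperoxide is about three pKa units more acidic than the primary alcohol and is an alpha-effect nucleophile, so with one equivalent of silyl chloride, an amine as the only base and no nucleophilic catalyst it should react first. The silyl peroxide stops the OOH group from adding to the aldehyde formed in step 11.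

Step 11
Reactants: 15 (3S,7R)-14-[(tert-butyldiphenylsilyl)oxy]-3,7-dimethyl-5-methylidene-3-[(triethylsilyl)peroxy]tetradecan-1-ol
Product: 17 (3S,7R)-14-[(tert-butyldiphenylsilyl)oxy]-3,7-dimethyl-5-methylidene-3-[(triethylsilyl)peroxy]tetradecanoic acid, via aldehyde 16 (not isolated)
Conditions: TEMPO (cat.), PhI(OAc)2, MeCN/pH 7 buffer, 0 °C to rt
Reagents that add atoms: water, O
Why: Oxoammonium-mediated oxidation of a primary alcohol; the hydrate of aldehyde 16 is oxidised further to the acid in the aqueous medium. The isolated 1,1-disubstituted alkene, the silyl peroxide and the TBDPS ether are not oxidised under these near-neutral conditions.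

Step 12
Reactants: 17 (3S,7R)-14-[(tert-butyldiphenylsilyl)oxy]-3,7-dimethyl-5-methylidene-3-[(triethylsilyl)peroxy]tetradecanoic acid
Product: 18 methyl (3S,7R)-14-[(tert-butyldiphenylsilyl)oxy]-3,7-dimethyl-5-methylidene-3-[(triethylsilyl)peroxy]tetradecanoate
Conditions: TMSCHN2, toluene/MeOH, 0 °C
Reagents that add atoms: (trimethylsilyl)diazomethane, C[Si](C)(C)C=[N+]=[N-]
Why: Methyl esterification by a diazoalkane under neutral conditions; no base is present that could eliminate the β-silylperoxy group.

Step 13
Reactants: 18 methyl (3S,7R)-14-[(tert-butyldiphenylsilyl)oxy]-3,7-dimethyl-5-methylidene-3-[(triethylsilyl)peroxy]tetradecanoate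
Product: 19 methyl (3S,7R)-14-[(tert-butyldiphenylsilyl)oxy]-3-hydroperoxy-3,7-dimethyl-5-methylidenetetradecanoate
Conditions: HCl (cat.), MeOH, 0 °C
Reagents that add atoms: none
Why: Acid-catalysed methanolysis of the Si–OO bond, the usual release of a hydroperoxide from a triethylsilyl peroxide; the primary TBDPS ether, the methyl ester and the alkene are stable to catalytic HCl at 0 °C.

Step 14
Reactants: 19 methyl (3S,7R)-14-[(tert-butyldiphenylsilyl)oxy]-3-hydroperoxy-3,7-dimethyl-5-methylidenetetradecanoate
Product: 20 methyl 2-[(3S,5R)-5-{(2R)-9-[(tert-butyldiphenylsilyl)oxy]-2-methylnonyl}-5-(iodomethyl)-3-methyl-1,2-dioxolan-3-yl]acetate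
Conditions: NIS (1.3 equiv), CH2Cl2, 0 °C to rt, dark; chromatographic separation of the C5 epimers
Reagents that add atoms: N-iodosuccinimide, O=C1CCC(=O)N1I
Why: Iodoperoxidation, the halocyclisation of an unsaturated hydroperoxide and the peroxide counterpart of iodoetherification, known for halomethyl 1,2-dioxolanes. NIS transfers I+ to the electron-rich C5=CH2 bond; the iodonium ion carries most of its positive charge on the fully substituted C5, and the terminal oxygen of the C3 hydroperoxide opens it there, anti to iodine, the proton going to succinimide. The ring O1–O2–C3–C4–C5 closes in the 5-exo-trig (Markovnikov) mode; the 6-endo mode would require attack at the unsubstituted CH2 and is not expected. The new stereocentre C5 is controlled only by C3 through an envelope-like transition state, and the required isomer has the iodomethyl group cis to the CH2CO2Me arm. Because methyl and CH2CO2Me differ little in size, little facial bias is expected; both C5 epimers should form and are separated here, where the iodomethyl group differentiates them most. The step also needs the hydroperoxide to be the only competent nucleophile and the O–O bond to survive the iodine source: the ester, the silyl ether and C7 are inert, no second alkene or free hydroxyl is present, and the reaction is run cold, dark and without acid or base.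

Step 15
Reactants: 20 methyl 2-[(3S,5R)-5-{(2R)-9-[(tert-butyldiphenylsilyl)oxy]-2-methylnonyl}-5-(iodomethyl)-3-methyl-1,2-dioxolan-3-yl]acetate
Product: 21 methyl 2-[(3S,5R)-5-{(2R)-9-[(tert-butyldiphenylsilyl)oxy]-2-methylnonyl}-3,5-dimethyl-1,2-dioxolan-3-yl]acetate
Conditions: Bu3SnH (10 equiv, about 2 M), Et3B (cat.), air, toluene, 0 °C
Reagents that add atoms: none
Why: Radical-chain hydrodeiodination; the primary radical on the exocyclic carbon is β to the peroxide and can collapse to an epoxide with O–O cleavage, so the stannane is used in large excess, at high concentration and at low temperature to make hydrogen transfer the faster event. C3 and C5 are not touched.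

Step 16
Reactants: 21 methyl 2-[(3S,5R)-5-{(2R)-9-[(tert-butyldiphenylsilyl)oxy]-2-methylnonyl}-3,5-dimethyl-1,2-dioxolan-3-yl]acetate
Product: 22 methyl 2-{(3S,5R)-5-[(2R)-9-hydroxy-2-methylnonyl]-3,5-dimethyl-1,2-dioxolan-3-yl}acetate
Conditions: TBAF, AcOH, THF, rt
Reagents that add atoms: none
Why: Fluoride cleavage of the silyl ether; buffering with AcOH keeps the medium from enolising the ester β to the peroxide.

Step 17
Reactants: 22 methyl 2-{(3S,5R)-5-[(2R)-9-hydroxy-2-methylnonyl]-3,5-dimethyl-1,2-dioxolan-3-yl}acetate
Product: 23 methyl 2-{(3S,5R)-3,5-dimethyl-5-[(2R)-2-methyl-9-oxononyl]-1,2-dioxolan-3-yl}acetate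
Conditions: Dess–Martin periodinane, CH2Cl2, rt
Reagents that add atoms: none
Why: Dess–Martin oxidation of the primary alcohol to the C14 aldehyde; the dialkyl peroxide and the ester are inert to the hypervalent iodine reagent.

Step 18
Reactants: 23 methyl 2-{(3S,5R)-3,5-dimethyl-5-[(2R)-2-methyl-9-oxononyl]-1,2-dioxolan-3-yl}acetate; 24 diethyl [(2E)-3-phenylprop-2-en-1-yl]phosphonate
Product: 26 methyl 2-{(3S,5R)-3,5-dimethyl-5-[(2R,9E,11E)-2-methyl-12-phenyldodeca-9,11-dien-1-yl]-1,2-dioxolan-3-yl}acetate, via lithiated phosphonate 25 (not isolated)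
Conditions: 24, n-BuLi (0.95 equiv per 24), THF, −78 °C; then 23, −78 °C to rt
Reagents that add atoms: none
Why: Horner–Wadsworth–Emmons olefination with an allylic phosphonate carbanion, which should give the new C14=C15 bond with E geometry and keep the E geometry of C16=C17. The carbanion is made with a slight deficit of base and meets the aldehyde at −78 °C, so that addition outruns deprotonation next to the ester.

Step 19
Reactants: 26 methyl 2-{(3S,5R)-3,5-dimethyl-5-[(2R,9E,11E)-2-methyl-12-phenyldodeca-9,11-dien-1-yl]-1,2-dioxolan-3-yl}acetate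
Product: 27 2-{(3S,5R)-3,5-dimethyl-5-[(2R,9E,11E)-2-methyl-12-phenyldodeca-9,11-dien-1-yl]-1,2-dioxolan-3-yl}acetic acid
Conditions: LiOH, THF/MeOH/H2O, 0 °C; then 1 M HCl
Reagents that add atoms: lithium hydroxide, [Li+].[OH-]
Why: Saponification of the methyl ester at low temperature, the usual last step for 1,2-dioxolane-3-acetic esters; neither peroxide carbon bears a hydrogen, so base-induced peroxide fragmentation through an α-hydrogen is impossible, and acidification gives the target.

## Compound list

1 | 6-bromohexan-1-ol | OCCCCCCBr | starting material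
2 | [(6-bromohexyl)oxy](tert-butyl)diphenylsilane | BrCCCCCCO[Si](c1ccccc1)(c1ccccc1)C(C)(C)C | intermediate
3 | (S)-3-bromo-2-methylpropan-1-ol | C[C@H](CBr)CO | starting material
4 | {6-[(tert-butyldiphenylsilyl)oxy]hexyl}magnesium bromide | Br[Mg]CCCCCCO[Si](c1ccccc1)(c1ccccc1)C(C)(C)C | intermediate
5 | (2R)-9-[(tert-butyldiphenylsilyl)oxy]-2-methylnonan-1-ol | C[C@H](CCCCCCCO[Si](c1ccccc1)(c1ccccc1)C(C)(C)C)CO | intermediate
6 | {[(8R)-9-bromo-8-methylnonyl]oxy}(tert-butyl)diphenylsilane | C[C@H](CCCCCCCO[Si](c1ccccc1)(c1ccccc1)C(C)(C)C)CBr | intermediate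
7 | (S)-mevalonolactone, (4S)-4-hydroxy-4-methyloxan-2-one | C[C@]1(O)CCOC(=O)C1 | starting material
8 | (3S)-3,5-dihydroxy-N-methoxy-N,3-dimethylpentanamide | CON(C)C(=O)C[C@@](C)(O)CCO | intermediate
9 | (3S)-3-hydroxy-5-[methoxy(methyl)amino]-3-methyl-5-oxopentyl 4-methylbenzenesulfonate | CON(C)C(=O)C[C@@](C)(O)CCOS(=O)(=O)c1ccc(C)cc1 | intermediate
10 | N-methoxy-N-methyl-2-[(2S)-2-methyloxetan-2-yl]acetamide | CON(C)C(=O)C[C@]1(C)CCO1 | intermediate
11 | {(2R)-9-[(tert-butyldiphenylsilyl)oxy]-2-methylnonyl}magnesium bromide | C[C@H](CCCCCCCO[Si](c1ccccc1)(c1ccccc1)C(C)(C)C)C[Mg]Br | intermediate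
12 | (4R)-11-[(tert-butyldiphenylsilyl)oxy]-4-methyl-1-[(2S)-2-methyloxetan-2-yl]undecan-2-one | C[C@H](CCCCCCCO[Si](c1ccccc1)(c1ccccc1)C(C)(C)C)CC(=O)C[C@]1(C)CCO1 | intermediate
13 | tert-butyl({(8R)-8-methyl-10-methylidene-11-[(2R)-2-methyloxetan-2-yl]undecyl}oxy)diphenylsilane | C[C@H](CCCCCCCO[Si](c1ccccc1)(c1ccccc1)C(C)(C)C)CC(=C)C[C@]1(C)CCO1 | intermediate
14 | (3S,7R)-14-[(tert-butyldiphenylsilyl)oxy]-3-hydroperoxy-3,7-dimethyl-5-methylidenetetradecan-1-ol | C[C@H](CCCCCCCO[Si](c1ccccc1)(c1ccccc1)C(C)(C)C)CC(=C)C[C@@](C)(CCO)OO | intermediate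
15 | (3S,7R)-14-[(tert-butyldiphenylsilyl)oxy]-3,7-dimethyl-5-methylidene-3-[(triethylsilyl)peroxy]tetradecan-1-ol | C[C@H](CCCCCCCO[Si](c1ccccc1)(c1ccccc1)C(C)(C)C)CC(=C)C[C@@](C)(CCO)OO[Si](CC)(CC)CC | intermediate
16 | (3S,7R)-14-[(tert-butyldiphenylsilyl)oxy]-3,7-dimethyl-5-methylidene-3-[(triethylsilyl)peroxy]tetradecanal | C[C@H](CCCCCCCO[Si](c1ccccc1)(c1ccccc1)C(C)(C)C)CC(=C)C[C@@](C)(CC=O)OO[Si](CC)(CC)CC | intermediate
17 | (3S,7R)-14-[(tert-butyldiphenylsilyl)oxy]-3,7-dimethyl-5-methylidene-3-[(triethylsilyl)peroxy]tetradecanoic acid | C[C@H](CCCCCCCO[Si](c1ccccc1)(c1ccccc1)C(C)(C)C)CC(=C)C[C@@](C)(CC(=O)O)OO[Si](CC)(CC)CC | intermediate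
18 | methyl (3S,7R)-14-[(tert-butyldiphenylsilyl)oxy]-3,7-dimethyl-5-methylidene-3-[(triethylsilyl)peroxy]tetradecanoate | C[C@H](CCCCCCCO[Si](c1ccccc1)(c1ccccc1)C(C)(C)C)CC(=C)C[C@@](C)(CC(=O)OC)OO[Si](CC)(CC)CC | intermediate
19 | methyl (3S,7R)-14-[(tert-butyldiphenylsilyl)oxy]-3-hydroperoxy-3,7-dimethyl-5-methylidenetetradecanoate | C[C@H](CCCCCCCO[Si](c1ccccc1)(c1ccccc1)C(C)(C)C)CC(=C)C[C@@](C)(CC(=O)OC)OO | intermediate
20 | methyl 2-[(3S,5R)-5-{(2R)-9-[(tert-butyldiphenylsilyl)oxy]-2-methylnonyl}-5-(iodomethyl)-3-methyl-1,2-dioxolan-3-yl]acetate | C[C@H](CCCCCCCO[Si](c1ccccc1)(c1ccccc1)C(C)(C)C)C[C@]1(CI)C[C@@](C)(CC(=O)OC)OO1 | intermediate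
21 | methyl 2-[(3S,5R)-5-{(2R)-9-[(tert-butyldiphenylsilyl)oxy]-2-methylnonyl}-3,5-dimethyl-1,2-dioxolan-3-yl]acetate | C[C@H](CCCCCCCO[Si](c1ccccc1)(c1ccccc1)C(C)(C)C)C[C@]1(C)C[C@@](C)(CC(=O)OC)OO1 | intermediate
22 | methyl 2-{(3S,5R)-5-[(2R)-9-hydroxy-2-methylnonyl]-3,5-dimethyl-1,2-dioxolan-3-yl}acetate | C[C@H](CCCCCCCO)C[C@]1(C)C[C@@](C)(CC(=O)OC)OO1 | intermediate
23 | methyl 2-{(3S,5R)-3,5-dimethyl-5-[(2R)-2-methyl-9-oxononyl]-1,2-dioxolan-3-yl}acetate | C[C@H](CCCCCCC=O)C[C@]1(C)C[C@@](C)(CC(=O)OC)OO1 | intermediate
24 | diethyl [(2E)-3-phenylprop-2-en-1-yl]phosphonate | CCOP(=O)(C/C=C/c1ccccc1)OCC | starting material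
25 | lithium salt of diethyl [(2E)-3-phenylprop-2-en-1-yl]phosphonate, carbanion at the carbon next to phosphorus | [Li+].CCOP(=O)([CH-]/C=C/c1ccccc1)OCC | intermediate
26 | methyl 2-{(3S,5R)-3,5-dimethyl-5-[(2R,9E,11E)-2-methyl-12-phenyldodeca-9,11-dien-1-yl]-1,2-dioxolan-3-yl}acetate | C[C@H](CCCCCC/C=C/C=C/c1ccccc1)C[C@]1(C)C[C@@](C)(CC(=O)OC)OO1 | intermediate
27 | 2-{(3S,5R)-3,5-dimethyl-5-[(2R,9E,11E)-2-methyl-12-phenyldodeca-9,11-dien-1-yl]-1,2-dioxolan-3-yl}acetic acid | C[C@H](CCCCCC/C=C/C=C/c1ccccc1)C[C@]1(C)C[C@@](C)(CC(=O)O)OO1 | target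

## Step count and least certain steps

Total: 19 steps. Longest linear sequence: 16 steps (steps 1–3 and 7–19 from 1; the branch from 7, steps 4–6 and 7–19, has the same length).

**Step 14 (key step).** The most likely problem is poor facial discrimination at C5, because the only controlling element is the small difference between the methyl group and the CH2CO2Me arm on C3, so that a large part of the material ends up as the unwanted C5 epimer. A second problem is oxidative consumption of the hydroperoxide by the iodine source. Fallback: cyclo-peroxymercuration. Setting out from 19, Hg(OAc)2 in CH2Cl2 with a trace of HClO4 should close the same ring to methyl 2-[(3S,5R)-5-[(acetoxymercurio)methyl]-5-{(2R)-9-[(tert-butyldiphenylsilyl)oxy]-2-methylnonyl}-3-methyl-1,2-dioxolan-3-yl]acetate F1. Peroxymercuration is reversible under acid, so the C5 epimers can equilibrate, and the mercury salt is not an oxidant for the hydroperoxide. Reduction of F1 with NaBH4 in a cold two-phase system replaces mercury by hydrogen and comes back to the route at 21, so that neither 20 nor the tin step is needed.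

**Step 9.** The oxetane may ionise before H2O2 arrives. This would erode the configuration at C3, cause elimination towards alkenes, and let the homoallylic C5=CH2 bond intercept the cation. An eroded C3 cannot be repaired later, because C7 is too remote to allow separation. Fallback: the peroxide is delivered intramolecularly. Setting out from 13, Mukaiyama–Isayama peroxidation (Co(acac)2, O2, Et3SiH) of the C5=CH2 bond gives the oxetane 13 with CH3 and OOSiEt3 on C5 F2 as both C5 epimers. K2CO3 in MeOH releases the C5 hydroperoxide of that oxetane F3. Catalytic TMSOTf then lets the C5 hydroperoxide open the oxetane at C3 from the rear (5-exo, inversion) to give the (3R,5R)-3-(2-hydroxyethyl)-3,5-dimethyl-1,2-dioxolane with the silyl-protected chain F4, and the C5 epimers are separated at this point. Oxidation with TEMPO and PhI(OAc)2 passes through the corresponding dioxolane acetaldehyde F5 to the dioxolane acetic acid F6, and TMSCHN2 returns to the route at 21. This fallback gives up the halocyclisation.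

**Step 10.** Silylation may not discriminate fully between the hydroperoxide and the primary alcohol, and the silyl peroxide may be lost during step 11; the free hydroperoxide would then add to the aldehyde and close a cyclic peroxyhemiacetal. Fallback: the alcohol is differentiated enzymatically and the peroxide is masked as a base-stable peroxyketal. Setting out from 14, immobilised Candida antarctica lipase B with vinyl acetate acylates only the primary hydroxyl to give the (3S,7R)-3-hydroperoxy acetate F7. 2-Methoxypropene and PPTS give its 2-methoxypropan-2-yl peroxyketal F8, and K2CO3 in MeOH removes the acetate to give the peroxyketal alcohol F9. Oxidation as in step 11 passes through the peroxyketal aldehyde F10 to the peroxyketal acid F11, TMSCHN2 gives the peroxyketal methyl ester F12, and aqueous AcOH in THF hydrolyses the peroxyketal and returns to the route at 19.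

**Step 15.** The β-peroxyalkyl radical may collapse to an epoxide with cleavage of the O–O bond before it is reduced, or the stannyl radical may attack the peroxide; either destroys the ring. Fallback: the ring is closed with a proton instead of an iodonium ion, so that no carbon radical next to the peroxide is ever formed. Setting out from 19, a catalytic strong acid (TfOH, CH2Cl2, −40 °C) should protonate the C5=CH2 bond at its CH2 terminus and let the C3 hydroperoxide capture the tertiary C5 cation. This is the intramolecular form of the classical acid-catalysed addition of tertiary hydroperoxides to 1,1-disubstituted alkenes, and it comes back to the route directly at 21 as the same pair of C5 epimers. It is held in reserve because the acid can also trigger rearrangement of the hydroperoxide and migration of the double bond.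

**Step 8.** Enolisation of the ketone towards C4 followed by β-elimination would open the oxetane, and the hindered ketone may react sluggishly. Fallback: Peterson olefination. Setting out from 12, Me3SiCH2MgCl with CeCl3 adds to the carbonyl group to give the tertiary β-hydroxysilane F13 (C5 bears OH and CH2SiMe3; mixture of C5 epimers). KH in THF then eliminates it; no carbonyl group is left at that stage, so no enolate can form, and the sequence returns to the route at 13.

## Further compounds

F1 | step 14 | methyl 2-[(3S,5R)-5-[(acetoxymercurio)methyl]-5-{(2R)-9-[(tert-butyldiphenylsilyl)oxy]-2-methylnonyl}-3-methyl-1,2-dioxolan-3-yl]acetate | C[C@H](CCCCCCCO[Si](c1ccccc1)(c1ccccc1)C(C)(C)C)C[C@]1(C[Hg]OC(C)=O)C[C@@](C)(CC(=O)OC)OO1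
F2 | step 9 | tert-butyl({(8R)-8,10-dimethyl-11-[(2S)-2-methyloxetan-2-yl]-10-[(triethylsilyl)peroxy]undecyl}oxy)diphenylsilane, both C5 epimers | C[C@H](CCCCCCCO[Si](c1ccccc1)(c1ccccc1)C(C)(C)C)CC(C)(OO[Si](CC)(CC)CC)C[C@]1(C)CCO1
F3 | step 9 | tert-butyl({(8R)-10-hydroperoxy-8,10-dimethyl-11-[(2S)-2-methyloxetan-2-yl]undecyl}oxy)diphenylsilane, both C5 epimers | C[C@H](CCCCCCCO[Si](c1ccccc1)(c1ccccc1)C(C)(C)C)CC(C)(OO)C[C@]1(C)CCO1
F4 | step 9 | 2-[(3R,5R)-5-{(2R)-9-[(tert-butyldiphenylsilyl)oxy]-2-methylnonyl}-3,5-dimethyl-1,2-dioxolan-3-yl]ethan-1-ol | C[C@H](CCCCCCCO[Si](c1ccccc1)(c1ccccc1)C(C)(C)C)C[C@]1(C)C[C@@](C)(CCO)OO1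
F5 | step 9 | 2-[(3S,5R)-5-{(2R)-9-[(tert-butyldiphenylsilyl)oxy]-2-methylnonyl}-3,5-dimethyl-1,2-dioxolan-3-yl]acetaldehyde | C[C@H](CCCCCCCO[Si](c1ccccc1)(c1ccccc1)C(C)(C)C)C[C@]1(C)C[C@@](C)(CC=O)OO1
F6 | step 9 | 2-[(3S,5R)-5-{(2R)-9-[(tert-butyldiphenylsilyl)oxy]-2-methylnonyl}-3,5-dimethyl-1,2-dioxolan-3-yl]acetic acid | C[C@H](CCCCCCCO[Si](c1ccccc1)(c1ccccc1)C(C)(C)C)C[C@]1(C)C[C@@](C)(CC(=O)O)OO1
F7 | step 10 | (3S,7R)-14-[(tert-butyldiphenylsilyl)oxy]-3-hydroperoxy-3,7-dimethyl-5-methylidenetetradecyl acetate | C[C@H](CCCCCCCO[Si](c1ccccc1)(c1ccccc1)C(C)(C)C)CC(=C)C[C@@](C)(CCOC(C)=O)OO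
F8 | step 10 | (3S,7R)-14-[(tert-butyldiphenylsilyl)oxy]-3-[(2-methoxypropan-2-yl)peroxy]-3,7-dimethyl-5-methylidenetetradecyl acetate | C[C@H](CCCCCCCO[Si](c1ccccc1)(c1ccccc1)C(C)(C)C)CC(=C)C[C@@](C)(CCOC(C)=O)OOC(C)(C)OC
F9 | step 10 | (3S,7R)-14-[(tert-butyldiphenylsilyl)oxy]-3-[(2-methoxypropan-2-yl)peroxy]-3,7-dimethyl-5-methylidenetetradecan-1-ol | C[C@H](CCCCCCCO[Si](c1ccccc1)(c1ccccc1)C(C)(C)C)CC(=C)C[C@@](C)(CCO)OOC(C)(C)OC
F10 | step 10 | (3S,7R)-14-[(tert-butyldiphenylsilyl)oxy]-3-[(2-methoxypropan-2-yl)peroxy]-3,7-dimethyl-5-methylidenetetradecanal | C[C@H](CCCCCCCO[Si](c1ccccc1)(c1ccccc1)C(C)(C)C)CC(=C)C[C@@](C)(CC=O)OOC(C)(C)OC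
F11 | step 10 | (3S,7R)-14-[(tert-butyldiphenylsilyl)oxy]-3-[(2-methoxypropan-2-yl)peroxy]-3,7-dimethyl-5-methylidenetetradecanoic acid | C[C@H](CCCCCCCO[Si](c1ccccc1)(c1ccccc1)C(C)(C)C)CC(=C)C[C@@](C)(CC(=O)O)OOC(C)(C)OC
F12 | step 10 | methyl (3S,7R)-14-[(tert-butyldiphenylsilyl)oxy]-3-[(2-methoxypropan-2-yl)peroxy]-3,7-dimethyl-5-methylidenetetradecanoate | C[C@H](CCCCCCCO[Si](c1ccccc1)(c1ccccc1)C(C)(C)C)CC(=C)C[C@@](C)(CC(=O)OC)OOC(C)(C)OC
F0 | step 15 | none | none
F13 | step 8 | (4R)-11-[(tert-butyldiphenylsilyl)oxy]-4-methyl-1-[(2S)-2-methyloxetan-2-yl]-2-[(trimethylsilyl)methyl]undecan-2-ol, both C5 epimers | C[C@H](CCCCCCCO[Si](c1ccccc1)(c1ccccc1)C(C)(C)C)CC(O)(C[Si](C)(C)C)C[C@]1(C)CCO1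
A1 | alternative 1 | tert-butyl({(8R)-9-[(3R,5S)-5-ethenyl-3,5-dimethyl-1,2-dioxolan-3-yl]-8-methylnonyl}oxy)diphenylsilane | C[C@H](CCCCCCCO[Si](c1ccccc1)(c1ccccc1)C(C)(C)C)C[C@]1(C)C[C@@](C)(C=C)OO1
A2 | alternative 1 | tert-butyl{[(8R)-9-(2-ethenyl-1,2-dimethylcyclopropyl)-8-methylnonyl]oxy}diphenylsilane, cyclopropane configuration not defined | C[C@H](CCCCCCCO[Si](c1ccccc1)(c1ccccc1)C(C)(C)C)CC1(C)CC1(C)C=C
A3 | alternative 2 | 2-[(3R,5R)-5-{(2R)-9-[(tert-butyldiphenylsilyl)oxy]-2-methylnonyl}-3,5-dimethyl-1,2-dioxolan-3-yl]ethan-1-ol | C[C@H](CCCCCCCO[Si](c1ccccc1)(c1ccccc1)C(C)(C)C)C[C@]1(C)C[C@@](C)(CCO)OO1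
A4 | alternative 2 | tert-butyl({(8R,10R)-10-hydroperoxy-8,10-dimethyl-11-[(2S)-2-methyloxetan-2-yl]undecyl}oxy)diphenylsilane | C[C@H](CCCCCCCO[Si](c1ccccc1)(c1ccccc1)C(C)(C)C)C[C@](OO)(C)C[C@]1(C)CCO1
A5 | alternative 3 | 2-[(3R,5R)-5-{(2R)-9-[(tert-butyldiphenylsilyl)oxy]-2-methylnonyl}-3,5-dimethyl-1,2-dioxolan-3-yl]ethyl acetate | C[C@H](CCCCCCCO[Si](c1ccccc1)(c1ccccc1)C(C)(C)C)C[C@]1(C)C[C@@](C)(CCOC(C)=O)OO1
A6 | alternative 3 | 3-methoxy-3-[(triethylsilyl)peroxy]butyl acetate | CC(=O)OCCC(C)(OC)OO[Si](CC)(CC)CC
A7 | alternative 3 | tert-butyl{[(8R)-8,10-dimethylundec-10-en-1-yl]oxy}diphenylsilane | C[C@H](CCCCCCCO[Si](c1ccccc1)(c1ccccc1)C(C)(C)C)CC(C)=C
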